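## The problem

The target is a C25 labdane-type acid. Its trans-decalin (rings A and B) carries six stereocentres (C4, C5, C6, C8, C9, C10). A nine-carbon chain on C9 contains an E-trisubstituted C13=C14 alkene and ends in an (R)-configured 4-methylbutenolide. Ring B is the crowded half: C10 is quaternary, C9 bears the chain, C8 is a tertiary 8α-carbinol with an axial methyl group, and C6 carries an equatorial 6α-hydroxyl next to the trans ring fusion. Once the C10 methyl group is in place it screens the β face, so C5, C6 and C8 can be set by reagent approach from α, and C9 prefers the equatorial β orientation. C4 (equatorial carboxyl C18, axial methyl syn to the C10 methyl) has no such helper: it must be made first and then control C10, or be made last under control of C10. The butenolide centre C16 is too remote for ring control and must come from a resolved or reagent-controlled building block, joined without base reaching its acidic γ-hydrogen. Three groups restrict late reagents: the butenolide (base: epimerisation, ring opening), the tertiary 8α-carbinol (strong acid: ionisation, elimination) and the peri pair 6α-OH/C18 carboxyl (lactonisation). The feature that opens ring B is that C9–C10 and C7–C8 are 1,4-related, the C8 carbinol maps onto an exocyclic methylene and 5α-H/6α-OH map onto a C5=C6 alkene. Ring B is therefore the adduct of a ring-A diene C10=C5–C6=C7 and the conjugated double bond of a buta-2,3-dienoate.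

## Retrosynthesis

**Target 35 back to 33 (O–Si and O–C(CH3)3 bonds).** The last operations are deprotections: desilylation of bis-silyl acid 34, which comes from tert-butyl ester 33. The tert-butyl ester is chosen for C18 over a methyl ester for three reasons. It is inert to borohydride, which allows chemoselective reduction at C11. It resists the alkoxide that appears at O-6. It can be released by loss of isobutene on silica, which avoids hydroxide (butenolide), strong protic acid (C8–O ionisation) and silyl triflate/amine (butenolide enolisation). TBS ethers on O-6 and O-8 keep these oxygens masked during that step and are removed last under weakly acidic fluoride conditions.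

**Butenolide 33 back to hydroxy ketone 30 and ketal 29 (C=C and ester C–O of the lactone).** The lactone is cut to the α-hydroxy methyl ketone 30 plus the two-carbon ylide 31; ring closure via ylide ester 32 is neutral. Closing the butenolide after the cross-coupling keeps its γ-hydrogen away from the basic coupling medium. During the coupling the ketone is held as dioxolane 29, so C16 is not enolisable. The forward reaction must acylate only the side-chain hydroxyl, which is why O-6 and O-8 carry acid-stable silyl groups.

**Ketal 29 back to vinyl decalin 20 and vinyl iodide 27 (C12–C13).** This cut divides the molecule into a decalin with a two-carbon handle and a seven-carbon chain piece, and it makes the E-alkene from a geometrically defined iodide. The neighbouring cuts are worse: C11–C12 needs substitution at a neopentyl-like carbon, C14–C15 needs a β-oxygenated alkyl metal, and an olefination at C13=C14 gives E/Z mixtures. A B-alkyl Suzuki–Miyaura coupling through borane 28 turns the vinyl group of 20 into the nucleophile in one flask. This saves the alcohol, iodide and zinc stages of a Negishi variant.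

**Vinyl iodide 27 back to 25, 23, 22 and 21 (C13–I/C14–H, C14–C15, epoxide C–O).** The iodide arises from 2-alkyne 25 by syn hydrozirconation (via 26) and iodinolysis. The alkyne arises by opening (R)-epoxide 23 with propynyllithium from propyne 24. The epoxide comes from catalogue vinyl dioxolane 21 by epoxidation to 22 and hydrolytic kinetic resolution. C16 is thereby fixed by a resolution of known type, and the methyl ketone is already masked.

**Vinyl decalin 20 back to triol 16 (C11=C12; two O–Si bonds; C11 oxidation level).** Methylenation of aldehyde 18 with salt 19, silylation of 17 and selective oxidation of the primary alcohol of 16 are functional-group steps on a fixed skeleton. The aldehyde sits on the equatorial, stable C9 configuration. Silylation of O-8 prevents retro-aldol opening of ring B under the ylide.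

**Triol 16 back to cycloadduct 11 (C6–O/C5–H, C8–O/C17–H, C11 reduction).** The three oxygens are introduced in the order reduction (12), hydration (14, via mercurial 13), hydroboration (16, via borane 15).
- Reduction first removes the base-sensitive β,γ-unsaturated ester.
- Hydration second uses the one reagent that distinguishes the open exocyclic alkene from the buried C5=C6 alkene.
- Hydroboration last then meets a single alkene. It sets 5α-H and 6α-OH in one step from the α face.

**Cycloadduct 11 back to diene 9 and allenoate 10 (C9–C10 and C7–C8; ring B).** This is the key disconnection. One intermolecular [4+2] step forms ring B, the quaternary C10, C9 with its carbon substituent, the C8 methylene and the C5=C6 handle. An allenoate is preferred to an acrylate or propiolate for two reasons: only it leaves the exocyclic alkene needed for the 8α-carbinol, and its central carbon carries no endo substituent, which helps with the hindered (Z)-substituted diene terminus. The forward reaction must deliver C7-to-C8 regiochemistry, α-face attack and the exo ester. The facial element is the weakest and is discussed under the risks.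

**Diene 9 back to keto ester 1 (C5–C6 vinyl bond; C10–CH3; C4–CH3).** The diene comes from enol triflate 7 and vinyltrifluoroborate 8. The triflate comes from ketone 5 (via enolate 6), which comes from 3 by methylation at the only enolisable position (via enolate 4). The quaternary centre of 3 is set first, by asymmetric phase-transfer methylation of the achiral β-keto ester 1 with 2. Placing the asymmetric step on the achiral substrate avoids running it on a racemic, already methylated ketone. The second methyl centre is destroyed on triflation, so its configuration is irrelevant.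

## Roads not taken

**Alternative 1:** The cut is the C18–O bond to O-6, and behind it a C–H bond of a 4,4-dimethyl decalin. In the forward sense PhI(OAc)2 and I2 under light convert the 6α-alcohol A1 into its hypoiodite. The 6α-alkoxy radical abstracts hydrogen from the only methyl group within reach, the equatorial 4α-methyl, and the 6,18-ether A2 closes.
- Merits: C4 becomes a stereocentre by geometry alone, with no enantioselective alkylation and no facial question at C10. The ring stereocentres can be taken from an abundant gem-dimethyl terpenoid.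
- Weak points: the 6α-oxygen is absent from such materials and must be introduced at an unactivated position over several steps. The ether carbon must then be raised two oxidation levels, and the resulting lactone must be opened with hydroxide before or beside a base-sensitive butenolide. The hypoiodite conditions also exclude an alkene in the chain.
- Comparison: on the C4 problem this road is clearly better than the chosen plan, whose weakest element is the facial bias of the cycloaddition. Against it the chosen plan carries C18 at the acid oxidation level from the first step, gets 6α-OH and 5α-H from one hydroboration, and needs fewer redox corrections.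

**Alternative 2:** The cut is C13–CH3 and C14–C15 in one operation. AlMe3 with Cp2ZrCl2 adds methyl and aluminium syn across the terminal alkyne A3; the alkenylalane, as its lithium alanate, opens epoxide 23 and gives A4.
- Merits: E geometry by syn carbometalation, no separate vinyl iodide, no palladium, and the same epoxide as here. A4 is the counterpart of 29.
- Weak points: it solves only the chain and leaves the decalin open. Alkyne A3 needs two more carbons on C11 than the vinyl group of 20. Excess Lewis-acidic AlMe3 meets a tertiary silyl ether and an ester. Alanate–epoxide openings usually need one partner in excess, which here is the advanced decalin.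
- Comparison: for the joining event itself this road is shorter (one pot against steps 15 and 16) and at least as good in alkene geometry. The chosen plan offers a near-stoichiometric, milder palladium coupling and a shorter route to its decalin partner. The two ideas are not exclusive: this chain assembly could be grafted onto the cycloadduct series.

**Alternative 3:** The cut is C3–C4. KN(SiMe3)2 converts the β,γ-unsaturated ester of iodide A5 into a dienolate whose α-carbon displaces the primary iodide on the C10 propyl chain. This closes ring A and makes C4 quaternary in A6.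
- Merits: intramolecular enolate alkylation is a dependable way to a quaternary centre. α- against γ-attack is decided by ring size, and C4 is set relative to C10.
- Weak points: A5 needs an enantioenriched ring-B piece with the C10 quaternary centre. The sense at C4 depends on the dienolate conformation about C4–C5, which is not obviously biased. A6 still lacks C11, C17 and the oxygens at C6 and C8, so most of ring B's functionality remains to be built from a 9-silyloxy group.
- Comparison: its bond-forming event is more certain than a cycloaddition onto a hindered diene. The chosen plan delivers ring B with C8, C9, C11, C17 and the C5=C6 handle in the same step, so far less remains afterwards.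

Key step: step 5

Remark (numbering): carbons carry labdane-type numbers: C1–C10 decalin, C11 on C9, C12–C16 chain (C16 is the butenolide carbinol carbon), C17 on C8, C18 the 4α-carboxyl carbon, C19 the 4β-methyl, C20 the 10β-methyl; α is the face opposite C20.

Remark (assumption): the sense of induction of the chiral catalysts in steps 1 and 13 is not derived here; in each case the antipode that gives the stated product is meant. Compounds 1, 2, 8, 10, 19, 21, 24 and 31 are taken to be catalogue materials.

Steps 12–15 form the side-chain branch.

Step 1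
Reactants: 1 tert-butyl 2-oxocyclohexane-1-carboxylate; 2 iodomethane
Product: 3 tert-butyl (1R)-1-methyl-2-oxocyclohexane-1-carboxylate
Conditions: chiral C2-symmetric N-spiro binaphthyl quaternary ammonium bromide (1 mol%), CsOH·H2O, toluene, −40 °C
Reagents that add atoms: none
Why: Asymmetric phase-transfer alkylation of a cyclic β-keto ester: the enolate is ion-paired with the chiral ammonium cation, which screens one face so that MeI enters from the other; bulky tert-butyl esters are the substrate class on which this reaction is most selective.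

Step 2
Reactants: 3 tert-butyl (1R)-1-methyl-2-oxocyclohexane-1-carboxylate; 2 iodomethane
Product: 5 tert-butyl (1R)-1,3-dimethyl-2-oxocyclohexane-1-carboxylate (C3 epimers), via lithium enolate 4 (not isolated)
Conditions: LiN(i-Pr)2, THF, −78 °C; MeI, −78 → −20 °C
Reagents that add atoms: none
Why: Kinetic enolate alkylation; C1 is quaternary, so only C3 can be deprotonated, and the new C3 centre is an inconsequential epimer mixture because it becomes sp2 in step 3.

Step 3
Reactants: 5 tert-butyl (1R)-1,3-dimethyl-2-oxocyclohexane-1-carboxylate
Product: 7 tert-butyl (1R)-1,3-dimethyl-2-(trifluoromethylsulfonyloxy)cyclohex-2-ene-1-carboxylate, via potassium enolate 6 (not isolated)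
Conditions: KN(SiMe3)2, THF, −78 °C; PhNTf2, −78 → 0 °C
Reagents that add atoms: N-phenylbis(trifluoromethanesulfonimide), O=S(=O)(N(c1ccccc1)S(=O)(=O)C(F)(F)F)C(F)(F)F
Why: O-Sulfonylation of the only possible enolate gives the tetrasubstituted enol triflate regiospecifically, as with other 2,2,6-trisubstituted cyclohexanones.

Step 4
Reactants: 7 tert-butyl (1R)-1,3-dimethyl-2-(trifluoromethylsulfonyloxy)cyclohex-2-ene-1-carboxylate; 8 potassium vinyltrifluoroborate
Product: 9 tert-butyl (1R)-2-ethenyl-1,3-dimethylcyclohex-2-ene-1-carboxylate (ring-A diene)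
Conditions: Pd(dppf)Cl2·CH2Cl2 (5 mol%), Cs2CO3, THF/H2O, 70 °C
Reagents that add atoms: none
Why: Suzuki–Miyaura coupling of an enol triflate with a vinyltrifluoroborate; zerovalent palladium inserts into the C–O bond, the wide-bite-angle ligand copes with the flanking quaternary carbon, and C4 is untouched.

Step 5
Reactants: 9 tert-butyl (1R)-2-ethenyl-1,3-dimethylcyclohex-2-ene-1-carboxylate; 10 ethyl buta-2,3-dienoate
Product: 11 tert-butyl 9β-(ethoxycarbonyl)-4β,10β-dimethyl-8-methylidenedecal-5-ene-4α-carboxylate (5-tert-butyl 1-ethyl (1S,5R,8aR)-5,8a-dimethyl-2-methylidene-1,2,3,5,6,7,8,8a-octahydronaphthalene-1,5-dicarboxylate)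
Conditions: toluene (concentrated), BHT (cat.), sealed tube, 110–120 °C
Reagents that add atoms: none
Why: Thermal, concerted but asynchronous normal-demand Diels–Alder reaction between the s-cis diene C10=C5–C6=C7 and the ester-conjugated C=C of the allenoate; the closest known reaction type is the drimane-type annulation of 2-vinylcyclohexenes with allenic and acetylenic esters. Ring B is closed by this intermolecular [4+2] cycloaddition as a cyclohexene, C7–C8 forming ahead of C9–C10, with C5=C6 left in the ring and the distal allene bond surviving as the C8 methylene. Regiochemistry follows from the largest HOMO coefficient at the unsubstituted diene terminus C7 and the largest LUMO coefficient at the central allene carbon, so the ester carbon lands on C9 next to C10. C10 is set by the diene face that is attacked: in the reacting conformer the C4–CH3 bond, the better σ-donor and the group that clashes more with H-6 when near the diene plane, should stand pseudoaxial on the β face, while the flat, electron-withdrawing ester lies near the plane, so the dienophile should add from α and push C20 to β. C9 is set by exo placement of the ester, away from the diene and cis to C20 in the product, giving 9β. The central allene carbon has no endo substituent, which is what lets this dienophile reach the hindered (Z)-substituted terminus C10. The step needs regiocontrol (electronic, secure), exo selectivity (steric; a 9α contaminant can be converged by kinetic α-face protonation of the ester dienolate) and α-face selectivity (a moderate substrate bias, the weakest element).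

Step 6
Reactants: 11 tert-butyl 9β-(ethoxycarbonyl)-4β,10β-dimethyl-8-methylidenedecal-5-ene-4α-carboxylate
Product: 12 tert-butyl 9β-(hydroxymethyl)-4β,10β-dimethyl-8-methylidenedecal-5-ene-4α-carboxylate
Conditions: LiBH4, THF, 0 → 40 °C
Reagents that add atoms: none
Why: Chemoselective borohydride reduction: the ethyl ester on the secondary C9 is reduced while the tert-butyl ester on the quaternary C4 is inert; no stereocentre is touched and the base-sensitive β,γ-unsaturated ester is removed early.

Step 7
Reactants: 12 tert-butyl 9β-(hydroxymethyl)-4β,10β-dimethyl-8-methylidenedecal-5-ene-4α-carboxylate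
Product: 14 tert-butyl 8α-hydroxy-9β-(hydroxymethyl)-4β,8β,10β-trimethyldecal-5-ene-4α-carboxylate, via alkylmercury acetate 13 (not isolated)
Conditions: Hg(OAc)2, THF/H2O, rt; then NaBH4, aq. NaOH, 0 °C
Reagents that add atoms: water, O
Why: Oxymercuration–demercuration (Markovnikov hydration): divalent mercury selects the open 1,1-disubstituted alkene over the C5=C6 alkene buried between two quaternary carbons, and water should attack C8 equatorially (α) because axial attack is blocked by the syn-axial C10 methyl, giving the 8α-carbinol.

Step 8
Reactants: 14 tert-butyl 8α-hydroxy-9β-(hydroxymethyl)-4β,8β,10β-trimethyldecal-5-ene-4α-carboxylate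
Product: 16 tert-butyl 6α,8α-dihydroxy-9β-(hydroxymethyl)-4β,8β,10β-trimethyl-trans-decalin-4α-carboxylate, via C6 alkylborane 15 (not isolated)
Conditions: BH3·THF (excess), THF, 0 °C → rt; then NaOH, H2O2, 0 °C
Reagents that add atoms: hydrogen peroxide, OO
Why: Hydroboration–oxidation: syn addition from the α face (β is screened by the axial C19 and C20 methyls), boron to the less substituted C6, sets 5α-H (trans fusion) and, after oxidation with retention, 6α-OH; the tert-butyl ester resists borane and the C6 alkoxide.

Step 9
Reactants: 16 tert-butyl 6α,8α-dihydroxy-9β-(hydroxymethyl)-4β,8β,10β-trimethyl-trans-decalin-4α-carboxylate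
Product: 17 tert-butyl 9β-formyl-6α,8α-dihydroxy-4β,8β,10β-trimethyl-trans-decalin-4α-carboxylate
Conditions: TEMPO (cat.), PhI(OAc)2, CH2Cl2, rt
Reagents that add atoms: none
Why: Nitroxyl-catalysed (oxoammonium) oxidation is selective for the primary alcohol over the hindered secondary 6α-OH and the tertiary 8α-OH; the 9β-aldehyde is the equatorial, stable epimer.

Step 10
Reactants: 17 tert-butyl 9β-formyl-6α,8α-dihydroxy-4β,8β,10β-trimethyl-trans-decalin-4α-carboxylate
Product: 18 tert-butyl 6α,8α-bis(tert-butyldimethylsilyloxy)-9β-formyl-4β,8β,10β-trimethyl-trans-decalin-4α-carboxylate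
Conditions: TBSOTf, 2,6-lutidine, CH2Cl2, −78 → 0 °C
Reagents that add atoms: tert-butyldimethylsilyl trifluoromethanesulfonate, CC(C)(C)[Si](C)(C)OS(=O)(=O)C(F)(F)F
Why: Silyl triflate silylation reaches both the hindered secondary and the tertiary hydroxyl; the TBS ethers block retro-aldol cleavage of C8–C9, keep O-6 away from C18, and survive the later ketal hydrolysis and ester cleavage.

Step 11
Reactants: 18 tert-butyl 6α,8α-bis(tert-butyldimethylsilyloxy)-9β-formyl-4β,8β,10β-trimethyl-trans-decalin-4α-carboxylate; 19 methyltriphenylphosphonium bromide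
Product: 20 tert-butyl 6α,8α-bis(tert-butyldimethylsilyloxy)-9β-ethenyl-4β,8β,10β-trimethyl-trans-decalin-4α-carboxylate
Conditions: 19, KN(SiMe3)2, THF, 0 °C; then 18, −78 → 0 °C
Reagents that add atoms: none
Why: Wittig methylenation; the unstabilised ylide adds to the aldehyde faster than it deprotonates C9, which in any case already has its stable configuration.

Step 12
Reactants: 21 2-ethenyl-2-methyl-1,3-dioxolane
Product: 22 rac-2-methyl-2-(oxiran-2-yl)-1,3-dioxolane
Conditions: mCPBA, CH2Cl2, rt
Reagents that add atoms: 3-chloroperbenzoic acid, O=C(OO)c1cccc(Cl)c1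
Why: Prilezhaev epoxidation of the monosubstituted alkene; the dioxolane keeps the latent methyl ketone inert.

Step 13
Reactants: 22 rac-2-methyl-2-(oxiran-2-yl)-1,3-dioxolane
Product: 23 2-methyl-2-[(2R)-oxiran-2-yl]-1,3-dioxolane
Conditions: chiral (salen)Co(OAc) [salen = N,N′-bis(3,5-di-tert-butylsalicylidene)-trans-cyclohexane-1,2-diamine dianion; trivalent cobalt; 0.5 mol%; the antipode that consumes the (S)-epoxide], H2O (0.55 equiv), THF, 0 °C → rt
Reagents that add atoms: none
Why: Hydrolytic kinetic resolution of a terminal epoxide: the (S)-enantiomer is hydrolysed to the diol and the (R)-epoxide is recovered (half of the material at most); a bulky fully substituted neighbour is the substrate type with high selectivity factors, and this step fixes C16.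

Step 14
Reactants: 23 2-methyl-2-[(2R)-oxiran-2-yl]-1,3-dioxolane; 24 prop-1-yne
Product: 25 (1R)-1-(2-methyl-1,3-dioxolan-2-yl)pent-3-yn-1-ol
Conditions: 24, n-BuLi, THF, −78 °C; BF3·OEt2; then 23, −78 °C
Reagents that add atoms: none
Why: BF3-promoted SN2 opening of a terminal epoxide by an alkynyllithium at the unsubstituted carbon, so the carbinol centre keeps its (R) configuration; −78 °C spares the ketal.

Step 15
Reactants: 25 (1R)-1-(2-methyl-1,3-dioxolan-2-yl)pent-3-yn-1-ol
Product: 27 (1R,3E)-4-iodo-1-(2-methyl-1,3-dioxolan-2-yl)pent-3-en-1-ol, via alkenylzirconocene chloride 26 (not isolated)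
Conditions: Cp2Zr(H)Cl (2.5 equiv), THF, rt → 40 °C; then I2, 0 °C
Reagents that add atoms: iodine, II
Why: Hydrozirconation–iodination: syn addition of Zr–H to the 2-alkyne places zirconium on the methyl-bearing carbon (the less hindered end, favoured further by equilibration with excess reagent and by the bulky zirconium alkoxide on the other side), and iodinolysis with retention gives the (E)-2-iodoalkene.

Step 16
Reactants: 20 tert-butyl 6α,8α-bis(tert-butyldimethylsilyloxy)-9β-ethenyl-4β,8β,10β-trimethyl-trans-decalin-4α-carboxylate; 27 (1R,3E)-4-iodo-1-(2-methyl-1,3-dioxolan-2-yl)pent-3-en-1-ol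
Product: 29 tert-butyl 6α,8α-bis(tert-butyldimethylsilyloxy)-9β-[(3E,6R)-6-hydroxy-3-methyl-6-(2-methyl-1,3-dioxolan-2-yl)hex-3-en-1-yl]-4β,8β,10β-trimethyl-trans-decalin-4α-carboxylate, via B-alkyl-9-BBN 28 (not isolated)
Conditions: 9-BBN, THF, rt → 40 °C; then 27, Pd(dppf)Cl2·CH2Cl2 (5 mol%), AsPh3, Cs2CO3, DMF/H2O, rt
Reagents that add atoms: none
Why: B-alkyl Suzuki–Miyaura coupling: 9-BBN hydroborates only the terminal vinyl group, at C12; transmetalation of the primary alkylborane to the alkenylpalladium iodide formed from zerovalent palladium and reductive elimination make C12–C13 with retention of the E geometry, and the ketal keeps C16 non-enolisable in the basic medium.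

Step 17
Reactants: 29 tert-butyl 6α,8α-bis(tert-butyldimethylsilyloxy)-9β-[(3E,6R)-6-hydroxy-3-methyl-6-(2-methyl-1,3-dioxolan-2-yl)hex-3-en-1-yl]-4β,8β,10β-trimethyl-trans-decalin-4α-carboxylate
Product: 30 tert-butyl 6α,8α-bis(tert-butyldimethylsilyloxy)-9β-[(3E,6R)-6-hydroxy-3-methyl-7-oxooct-3-en-1-yl]-4β,8β,10β-trimethyl-trans-decalin-4α-carboxylate
Conditions: TsOH·H2O (cat.), acetone/H2O, rt
Reagents that add atoms: water, O
Why: Acid-catalysed ketal hydrolysis; the hindered secondary and tertiary TBS ethers and the tert-butyl ester survive dilute aqueous acid, so the side-chain hydroxyl is the only free alcohol afterwards.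

Step 18
Reactants: 30 tert-butyl 6α,8α-bis(tert-butyldimethylsilyloxy)-9β-[(3E,6R)-6-hydroxy-3-methyl-7-oxooct-3-en-1-yl]-4β,8β,10β-trimethyl-trans-decalin-4α-carboxylate; 31 ketenylidenetriphenylphosphorane
Product: 33 tert-butyl 6α,8α-bis(tert-butyldimethylsilyloxy)-4β,8β,10β-trimethyl-9β-{(3E)-3-methyl-5-[(2R)-3-methyl-5-oxo-2,5-dihydrofuran-2-yl]pent-3-en-1-yl}-trans-decalin-4α-carboxylate, via phosphoranylideneacetate ester 32 (not isolated)
Conditions: Ph3P=C=C=O, toluene, 80 °C
Reagents that add atoms: none
Why: The alcohol adds to the ketene ylide and the resulting acyl ylide closes onto the neighbouring ketone by intramolecular Wittig reaction (butenolide closure by C=C formation); the medium is neutral, so C16 next to the ketone is not epimerised.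

Step 19
Reactants: 33 tert-butyl 6α,8α-bis(tert-butyldimethylsilyloxy)-4β,8β,10β-trimethyl-9β-{(3E)-3-methyl-5-[(2R)-3-methyl-5-oxo-2,5-dihydrofuran-2-yl]pent-3-en-1-yl}-trans-decalin-4α-carboxylate
Product: 34 6α,8α-bis(tert-butyldimethylsilyloxy)-4β,8β,10β-trimethyl-9β-{(3E)-3-methyl-5-[(2R)-3-methyl-5-oxo-2,5-dihydrofuran-2-yl]pent-3-en-1-yl}-trans-decalin-4α-carboxylic acid
Conditions: silica gel, toluene, reflux
Reagents that add atoms: none
Why: Surface-acid-assisted thermal loss of isobutene from a tert-butyl ester, a known method that leaves tert-alkyl ethers and silyl ethers intact; it avoids strong protic acid (ionisation at C8) and silyl triflate/amine (enolisation of the butenolide).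

Step 20
Reactants: 34 6α,8α-bis(tert-butyldimethylsilyloxy)-4β,8β,10β-trimethyl-9β-{(3E)-3-methyl-5-[(2R)-3-methyl-5-oxo-2,5-dihydrofuran-2-yl]pent-3-en-1-yl}-trans-decalin-4α-carboxylic acid
Product: 35 6α,8α-dihydroxy-4β,8β,10β-trimethyl-9β-{(3E)-3-methyl-5-[(2R)-3-methyl-5-oxo-2,5-dihydrofuran-2-yl]pent-3-en-1-yl}-trans-decalin-4α-carboxylic acid (CNP0387770.1)
Conditions: aq. HF (48%), MeCN, 0 °C → rt
Reagents that add atoms: none
Why: Fluoride-assisted cleavage of both TBS ethers under weakly acidic conditions, to which the butenolide, the tertiary carbinol and the trisubstituted alkene are stable.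

## Compound list

1 | tert-butyl 2-oxocyclohexane-1-carboxylate | O=C1CCCCC1C(=O)OC(C)(C)C | starting material
2 | iodomethane | CI | starting material
3 | tert-butyl (1R)-1-methyl-2-oxocyclohexane-1-carboxylate | O=C1CCCC[C@@]1(C)C(=O)OC(C)(C)C | intermediate
4 | lithium enolate of 3 (not isolated) | [Li+].[O-]C1=CCCC[C@@]1(C)C(=O)OC(C)(C)C | intermediate
5 | tert-butyl (1R)-1,3-dimethyl-2-oxocyclohexane-1-carboxylate (C3 epimers) | CC1CCC[C@@](C)(C(=O)OC(C)(C)C)C1=O | intermediate
6 | potassium enolate of 5 (not isolated) | [K+].[O-]C1=C(C)CCC[C@@]1(C)C(=O)OC(C)(C)C | intermediate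
7 | tert-butyl (1R)-1,3-dimethyl-2-(trifluoromethylsulfonyloxy)cyclohex-2-ene-1-carboxylate | CC=1CCC[C@@](C)(C(=O)OC(C)(C)C)C=1OS(=O)(=O)C(F)(F)F | intermediate
8 | potassium vinyltrifluoroborate | C=C[B-](F)(F)F.[K+] | starting material
9 | tert-butyl (1R)-2-ethenyl-1,3-dimethylcyclohex-2-ene-1-carboxylate | CC=1CCC[C@@](C)(C(=O)OC(C)(C)C)C=1C=C | intermediate
10 | ethyl buta-2,3-dienoate | C=C=CC(=O)OCC | starting material
11 | tert-butyl 9β-(ethoxycarbonyl)-4β,10β-dimethyl-8-methylidenedecal-5-ene-4α-carboxylate | CCOC(=O)[C@@H]1[C@@]2(C)CCC[C@@](C)(C(=O)OC(C)(C)C)C2=CCC1=C | intermediate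
12 | tert-butyl 9β-(hydroxymethyl)-4β,10β-dimethyl-8-methylidenedecal-5-ene-4α-carboxylate | OC[C@@H]1[C@@]2(C)CCC[C@@](C)(C(=O)OC(C)(C)C)C2=CCC1=C | intermediate
13 | tert-butyl 8β-(acetoxymercuriomethyl)-8α-hydroxy-9β-(hydroxymethyl)-4β,10β-dimethyldecal-5-ene-4α-carboxylate (not isolated) | OC[C@@H]1[C@@]2(C)CCC[C@@](C)(C(=O)OC(C)(C)C)C2=CC[C@@]1(C[Hg]OC(C)=O)O | intermediate
14 | tert-butyl 8α-hydroxy-9β-(hydroxymethyl)-4β,8β,10β-trimethyldecal-5-ene-4α-carboxylate | OC[C@@H]1[C@@]2(C)CCC[C@@](C)(C(=O)OC(C)(C)C)C2=CC[C@@]1(C)O | intermediate
15 | 6α-boryl-5α-H adduct of 14 (not isolated) | OC[C@@H]1[C@@]2(C)CCC[C@@](C)(C(=O)OC(C)(C)C)[C@@H]2[C@@H](B)C[C@@]1(C)O | intermediate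
16 | tert-butyl 6α,8α-dihydroxy-9β-(hydroxymethyl)-4β,8β,10β-trimethyl-trans-decalin-4α-carboxylate | OC[C@@H]1[C@@]2(C)CCC[C@@](C)(C(=O)OC(C)(C)C)[C@@H]2[C@@H](O)C[C@@]1(C)O | intermediate
17 | tert-butyl 9β-formyl-6α,8α-dihydroxy-4β,8β,10β-trimethyl-trans-decalin-4α-carboxylate | O=C[C@@H]1[C@@]2(C)CCC[C@@](C)(C(=O)OC(C)(C)C)[C@@H]2[C@@H](O)C[C@@]1(C)O | intermediate
18 | tert-butyl 6α,8α-bis(tert-butyldimethylsilyloxy)-9β-formyl-4β,8β,10β-trimethyl-trans-decalin-4α-carboxylate | O=C[C@@H]1[C@@]2(C)CCC[C@@](C)(C(=O)OC(C)(C)C)[C@@H]2[C@@H](O[Si](C)(C)C(C)(C)C)C[C@@]1(C)O[Si](C)(C)C(C)(C)C | intermediate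
19 | methyltriphenylphosphonium bromide | C[P+](c1ccccc1)(c1ccccc1)c1ccccc1.[Br-] | starting material
20 | tert-butyl 6α,8α-bis(tert-butyldimethylsilyloxy)-9β-ethenyl-4β,8β,10β-trimethyl-trans-decalin-4α-carboxylate | C=C[C@@H]1[C@@]2(C)CCC[C@@](C)(C(=O)OC(C)(C)C)[C@@H]2[C@@H](O[Si](C)(C)C(C)(C)C)C[C@@]1(C)O[Si](C)(C)C(C)(C)C | intermediate
21 | 2-ethenyl-2-methyl-1,3-dioxolane | C=CC1(C)OCCO1 | starting material
22 | rac-2-methyl-2-(oxiran-2-yl)-1,3-dioxolane | CC1(OCCO1)C1CO1 | intermediate
23 | 2-methyl-2-[(2R)-oxiran-2-yl]-1,3-dioxolane | CC1(OCCO1)[C@H]1CO1 | intermediate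
24 | prop-1-yne | CC#C | starting material
25 | (1R)-1-(2-methyl-1,3-dioxolan-2-yl)pent-3-yn-1-ol | CC1(OCCO1)[C@H](O)CC#CC | intermediate
26 | (E)-alkenylzirconocene chloride of 25, as its zirconium alkoxide (not isolated) | CC1(OCCO1)[C@H](O[Zr](Cl)(C2C=CC=C2)C2C=CC=C2)C/C=C(\C)[Zr](Cl)(C2C=CC=C2)C2C=CC=C2 | intermediate
27 | (1R,3E)-4-iodo-1-(2-methyl-1,3-dioxolan-2-yl)pent-3-en-1-ol | CC1(OCCO1)[C@H](O)C/C=C(\C)I | intermediate
28 | B-alkyl-9-BBN from 20 (boron on C12; not isolated) | C1CCC2CCCC1B2CC[C@@H]3[C@@]4(C)CCC[C@@](C)(C(=O)OC(C)(C)C)[C@@H]4[C@@H](O[Si](C)(C)C(C)(C)C)C[C@@]3(C)O[Si](C)(C)C(C)(C)C | intermediate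
29 | tert-butyl 6α,8α-bis(tert-butyldimethylsilyloxy)-9β-[(3E,6R)-6-hydroxy-3-methyl-6-(2-methyl-1,3-dioxolan-2-yl)hex-3-en-1-yl]-4β,8β,10β-trimethyl-trans-decalin-4α-carboxylate | CC1(OCCO1)[C@H](O)C/C=C(\C)CC[C@@H]2[C@@]3(C)CCC[C@@](C)(C(=O)OC(C)(C)C)[C@@H]3[C@@H](O[Si](C)(C)C(C)(C)C)C[C@@]2(C)O[Si](C)(C)C(C)(C)C | intermediate
30 | tert-butyl 6α,8α-bis(tert-butyldimethylsilyloxy)-9β-[(3E,6R)-6-hydroxy-3-methyl-7-oxooct-3-en-1-yl]-4β,8β,10β-trimethyl-trans-decalin-4α-carboxylate | CC(=O)[C@H](O)C/C=C(\C)CC[C@@H]1[C@@]2(C)CCC[C@@](C)(C(=O)OC(C)(C)C)[C@@H]2[C@@H](O[Si](C)(C)C(C)(C)C)C[C@@]1(C)O[Si](C)(C)C(C)(C)C | intermediate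
31 | ketenylidenetriphenylphosphorane | O=C=C=P(c1ccccc1)(c1ccccc1)c1ccccc1 | starting material
32 | (triphenylphosphoranylidene)acetate ester of 30 at O-16 (not isolated) | CC(=O)[C@H](OC(=O)C=P(c1ccccc1)(c1ccccc1)c1ccccc1)C/C=C(\C)CC[C@@H]1[C@@]2(C)CCC[C@@](C)(C(=O)OC(C)(C)C)[C@@H]2[C@@H](O[Si](C)(C)C(C)(C)C)C[C@@]1(C)O[Si](C)(C)C(C)(C)C | intermediate
33 | tert-butyl 6α,8α-bis(tert-butyldimethylsilyloxy)-4β,8β,10β-trimethyl-9β-{(3E)-3-methyl-5-[(2R)-3-methyl-5-oxo-2,5-dihydrofuran-2-yl]pent-3-en-1-yl}-trans-decalin-4α-carboxylate | CC1=CC(=O)O[C@@H]1C/C=C(\C)CC[C@@H]1[C@@]2(C)CCC[C@@](C)(C(=O)OC(C)(C)C)[C@@H]2[C@@H](O[Si](C)(C)C(C)(C)C)C[C@@]1(C)O[Si](C)(C)C(C)(C)C | intermediate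
34 | 6α,8α-bis(tert-butyldimethylsilyloxy) acid corresponding to 33 | CC1=CC(=O)O[C@@H]1C/C=C(\C)CC[C@@H]1[C@@]2(C)CCC[C@@](C)(C(=O)O)[C@@H]2[C@@H](O[Si](C)(C)C(C)(C)C)C[C@@]1(C)O[Si](C)(C)C(C)(C)C | intermediate
35 | CNP0387770.1: 6α,8α-dihydroxy-4β,8β,10β-trimethyl-9β-{(3E)-3-methyl-5-[(2R)-3-methyl-5-oxo-2,5-dihydrofuran-2-yl]pent-3-en-1-yl}-trans-decalin-4α-carboxylic acid | CC1=CC(=O)O[C@@H]1C/C=C(\C)CC[C@@H]1[C@@]2(C)CCC[C@@](C)(C(=O)O)[C@@H]2[C@@H](O)C[C@@]1(C)O | target

## Step count and risks

Total: 20 steps. Longest linear sequence: 16 steps (steps 1–11 and 16–20). The side-chain branch is 4 steps (12–15).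

**Step 5 (key step).** The most likely failure is poor discrimination between the two diene faces at C10. The bias rests on a small conformational preference at C4 (methyl against ester pseudoaxial), and steric and stereoelectronic arguments do not all point the same way. A second problem is the slow reaction of the hindered (Z)-substituted diene, which forces temperatures at which the allenoate oligomerises. The fallback replaces substrate control by reagent control. Starting from diene 9, the cycloaddition is run with (4R)-4-benzyl-3-(buta-2,3-dienoyl)-1,3-oxazolidin-2-one F1 under Me2AlCl chelation in CH2Cl2 at low temperature. F1 is made from (4R)-4-benzyl-1,3-oxazolidin-2-one and but-3-ynoic acid by N-acylation and amine-induced isomerisation. The chelated imide is a much stronger dienophile, and its auxiliary fixes the absolute configuration at C9. Combined with exo addition, this dictates the diene face (the antipodal auxiliary is used if the 4R series proves mismatched). The imide cycloadduct F2 is then reduced with LiBH4, which removes the auxiliary and gives alcohol 12, where the route is rejoined.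

**Step 8.** The likely failure is slow or incomplete hydroboration of a trisubstituted alkene lying between two quaternary carbons. The fallback sets out from diol 14, in which C5=C6 is the only alkene. Peracid epoxidation from the open α face gives the 5α,6α-epoxide F3. Reductive opening with Cp2TiCl (trivalent titanium, from Cp2TiCl2 and Zn) and 1,4-cyclohexadiene in THF cleaves the C5–O bond to the tertiary radical. This keeps the 6α-oxygen, and hydrogen is delivered to C5 from the α face, giving triol 16.

**Step 19.** The likely failures are incomplete ester cleavage on the silica surface, or elimination at C8 and partial loss of silyl groups at reflux. The fallback changes the carboxyl protecting group before the butenolide exists, setting out from ketal 29.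
1. TMSOTf and 2,6-lutidine in CH2Cl2, followed by K2CO3/MeOH work-up, convert the tert-butyl ester into acid F4.
2. Allyl bromide and K2CO3 in DMF give allyl ester F5 (no hydroboration follows this point).
3. Ketal hydrolysis as in step 17 gives hydroxy ketone F6.
4. Ph3P=C=C=O as in step 18 gives the butenolide allyl ester F7.
5. Pd(PPh3)4 (zerovalent palladium) and morpholine in THF remove the allyl group under neutral conditions and return the route to acid 34.

**Step 1.** The likely failure is erosion of enantioselectivity, because iodomethane is the smallest and least discriminating electrophile for this reaction class; the optical purity of the whole route is fixed here. The fallback uses a covalent auxiliary, setting out from 1. Condensation with tert-butyl L-valinate gives the chiral enamine F8. Lithiation with LiN(i-Pr)2 and methylation with MeI, in the solvent and ligand combination that exposes the face leading to (R), give the methylated imine F9. Mild aqueous acid hydrolyses F9 to 3, with recovery of the amino ester.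

**Step 7.** The likely failure is insufficient equatorial selectivity in the capture of the mercurinium ion at C8, or interference by the neighbouring hydroxyl. The fallback is a radical hydration: Mukaiyama hydration of 12 with Co(acac)2 (divalent cobalt), PhSiH3 and O2 in i-PrOH/THF, with reductive work-up. It also prefers the open 1,1-disubstituted alkene and traps the C8 radical from the less hindered α face, arriving at 14 directly. It makes no new isolated compound (F0).

## Further compounds

F1 | step 5 | (4R)-4-benzyl-3-(buta-2,3-dienoyl)-1,3-oxazolidin-2-one | C=C=CC(=O)N1[C@H](Cc2ccccc2)COC1=O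
F2 | step 5 | imide cycloadduct: N-acyl oxazolidinone analogue of 11 at C11 | O=C1OC[C@@H](Cc2ccccc2)N1C(=O)[C@@H]1[C@@]2(C)CCC[C@@](C)(C(=O)OC(C)(C)C)C2=CCC1=C
F3 | step 8 | 5α,6α-epoxide of 14 | OC[C@@H]1[C@@]2(C)CCC[C@@](C)(C(=O)OC(C)(C)C)[C@@]23O[C@H]3C[C@@]1(C)O
F4 | step 19 | C18 carboxylic acid corresponding to 29 | CC1(OCCO1)[C@H](O)C/C=C(\C)CC[C@@H]2[C@@]3(C)CCC[C@@](C)(C(=O)O)[C@@H]3[C@@H](O[Si](C)(C)C(C)(C)C)C[C@@]2(C)O[Si](C)(C)C(C)(C)C
F5 | step 19 | allyl ester corresponding to 29 | CC1(OCCO1)[C@H](O)C/C=C(\C)CC[C@@H]2[C@@]3(C)CCC[C@@](C)(C(=O)OCC=C)[C@@H]3[C@@H](O[Si](C)(C)C(C)(C)C)C[C@@]2(C)O[Si](C)(C)C(C)(C)C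
F6 | step 19 | allyl ester corresponding to 30 | CC(=O)[C@H](O)C/C=C(\C)CC[C@@H]1[C@@]2(C)CCC[C@@](C)(C(=O)OCC=C)[C@@H]2[C@@H](O[Si](C)(C)C(C)(C)C)C[C@@]1(C)O[Si](C)(C)C(C)(C)C
F7 | step 19 | allyl ester corresponding to 33 | CC1=CC(=O)O[C@@H]1C/C=C(\C)CC[C@@H]1[C@@]2(C)CCC[C@@](C)(C(=O)OCC=C)[C@@H]2[C@@H](O[Si](C)(C)C(C)(C)C)C[C@@]1(C)O[Si](C)(C)C(C)(C)C
F8 | step 1 | tert-butyl 2-{[(2S)-1-tert-butoxy-3-methyl-1-oxobutan-2-yl]amino}cyclohex-1-ene-1-carboxylate | CC(C)[C@H](NC1=C(CCCC1)C(=O)OC(C)(C)C)C(=O)OC(C)(C)C
F9 | step 1 | tert-butyl (1R)-2-{[(2S)-1-tert-butoxy-3-methyl-1-oxobutan-2-yl]imino}-1-methylcyclohexane-1-carboxylate | CC(C)[C@H](N=C1CCCC[C@@]1(C)C(=O)OC(C)(C)C)C(=O)OC(C)(C)C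
F0 | step 7 | none | none
A1 | alternative 1 | 6α-hydroxy-4,4,8β,10β-tetramethyl-trans-decalin 8α,11-diol acetonide | CC1(C)OC[C@@H]2[C@@]3(C)CCCC(C)(C)[C@@H]3[C@@H](O)C[C@@]2(C)O1
A2 | alternative 1 | 6α,18-ether of the 8α,11-diol acetonide | CC1(C)OC[C@@H]2[C@@]3(C)CCC[C@@](C)(CO4)[C@@H]3[C@@H]4C[C@@]2(C)O1
A3 | alternative 2 | 2-(trimethylsilyl)ethyl 9β-(but-3-yn-1-yl)-6α,8α-bis(triethylsilyloxy)-4β,8β,10β-trimethyl-trans-decalin-4α-carboxylate | C#CCC[C@@H]1[C@@]2(C)CCC[C@@](C)(C(=O)OCC[Si](C)(C)C)[C@@H]2[C@@H](O[Si](CC)(CC)CC)C[C@@]1(C)O[Si](CC)(CC)CC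
A4 | alternative 2 | homoallylic alcohol with masked methyl ketone | CC1(OCCO1)[C@H](O)C/C=C(\C)CC[C@@H]2[C@@]3(C)CCC[C@@](C)(C(=O)OCC[Si](C)(C)C)[C@@H]3[C@@H](O[Si](CC)(CC)CC)C[C@@]2(C)O[Si](CC)(CC)CC
A5 | alternative 3 | methyl 2-[5-(tert-butyldimethylsilyloxy)-6-(3-iodopropyl)-6-methylcyclohex-1-en-1-yl]propanoate | COC(=O)C(C)C1=CCC[C@H](O[Si](C)(C)C(C)(C)C)[C@@]1(C)CCCI
A6 | alternative 3 | 5-ene decalin ester with C4 quaternary | CC(C)(C)[Si](C)(C)O[C@@H]1[C@@]2(C)CCC[C@@](C)(C(=O)OC)C2=CCC1
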